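Time is the gap here: Monday's readings on this flask stop at 60.0 min, and the question stands at 2.5 h.

the same everywhere: Q 0.25 M
- Monday's: X 0.95 equiv; the very flask that is asked about, followed so far
- flask: X 0.950 equiv; time 2.5 h; volume of the second phase over the first 0.50

Monday's run (percent of the Q charged)

| time / min | J / % | Q / % |
|---|---|---|
| 8.00 | 2.5 | 97.7 |
| 15.0 | 4.1 | 96.1 |
| 25.0 | 6.7 | 92.9 |
| 30.0 | 7.7 | 91.6 |
| 40.0 | 9.3 | 88.6 |
| 50.0 | 11.3 | 86.5 |
| 60.0 | 12.6 | 85.1 |

(scatter of a reading: 0.3 percentage points)

- in the second phase: X; everything else is in the first
- charges count per volume of the first phase; a concentration in a rate is the amount of a species over the volume of its own phase; every rate counts per litre of the first phase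
- the analysis behind the earlier runs scatters by 0.3 percentage points, standard deviation
- the earlier runs hold the two phases in the same ratio of volumes as the flask asked about

- oak: doubling the transfer coefficient of X, all else as stated
- cedar: doubling the amount of X, all else as stated

- how much J there is at 2.5 h, in percent of the Q charged
- the change that raises the amount of J at 2.5 h, in percent of the Q charged most ("none" if none brings more than 2 percentage points) (oak / cedar / none)
- amount of J at 2.5 h, in percent of the Q charged, after oak

I work in powers of ten. At 60.0 min Q reads 85.1%, so it has lost 0.0701 of a decade. I take that as a steady clock, a first-order fall, which stretches to 0.175 of a decade at 2.5 h. So I expect the share of Q left to be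

q = 66.8%

Then J. The lost share is the Q gone minus the J found, 2.3 percentage points at the last reading. Let r be the ratio of J's loss to Q's loss, each per unit of itself; early in a run r is about twice the lost share over the square of the Q gone, which gives 2.07. From r and q I reckon

J = (q − q^r) / (r − 1) = 21.9%

The weak link is r: that lost share rests on one line of readings, each scattering by 0.3 points. So I reforge it, summing lost shares and squares over the last 3 readings:

r = 2.47, so J = 20.3%

I carry this loss ratio, J's loss per unit of J over Q's loss per unit of Q, the selectivity factor. I commit to 20.3% and have no reckoning of my own for the two changes.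

The forecast says 23% (19.5% to 27%), with cedar best and 24% after oak (20.5% to 29%). It reads the missing balance as a loss, “which suggests J is being consumed further”, and takes a ratio of 1.7, lower than mine.

The flask gives 17.5%. Cedar adds 5.1 points and oak 2.6 points, so cedar is best, and oak ends at 20.1%.

    Q + L → J (k = 2.10 L mol⁻¹ min⁻¹)
    L ⇌ X, rate k2*([L] - [X]/K2) per volume of the first phase (partition coefficient = 87.3, kL = 0.211 min⁻¹)
    L + J → G (k = 2.94 L mol⁻¹ min⁻¹)
    J → E (k = 0.00437 min⁻¹)

Put into the same reckoning, the flask's Q of 68.3% at 2.5 h and my ratio of 2.47 give 19.9% of J, and the flask holds less than that, at 17.5%. The neighbouring flask has the same charges and is read at 10 h. Its Q stands at 37.9%, so the ratio gives 19.6% of J, but that flask holds less, 8.81%, beside 35.1% of E.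

All runs stem from a simulated flask for an exercise; scatter was added.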